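## Structural features

The target is a bicyclic diterpenoid with labdane connectivity (labdane numbering is used throughout): a trans-fused decalin, rings A and B sharing the C5–C10 bond, with a C9 (E)-3-methylpent-3-enyl chain that ends in the C15 acetate. Its configuration is (2S,3R,5S,9R,10S), the antipodal (ent) labdane series: C20 on C10 and the C11 chain on C9 lie on one face; H5, H9, the equatorial C2 acetate and the axial C3 hydroxyl lie on the other. The five stereocentres form two adjacent pairs and a hinge: C2/C3 on ring A, C9/C10 at the quaternary ring-fusion carbon, and C5 next to C10 and to the gem-dimethyl carbon C4. Fragile points are the two acetates (the C2 acetate can migrate to the neighbouring C3 hydroxyl under base, the C15 acetate is allylic) and the trisubstituted C7=C8 alkene, which can drift to C8=C9 or C8=C17 under acid. The real difficulties are the quaternary C10 flanked by the C9 and C5 stereocentres and by C4, the exact placement of the only ring alkene, and two cis oxygens on neighbouring hindered carbons. The ring alkene C7=C8 with C17 on C8 lies exactly where a butenyl arm on C5 (C6, C7) and an isopropenyl group on C9 (C8, C17) meet, so ring B can be closed last by olefin metathesis on a ring A compound that already holds C5, C9 and C10. Ring A with its gem-dimethyl group, C20 and the C5 configuration maps onto (R)-α-ionone.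

## Logic of the disconnections

29 from 28: the C3–H bond is cut, carbinol back to ketone. The axial C3 alcohol cis to the C2 acetate is the less stable arrangement and is best set last by a bulky hydride on a ketone with one quaternary neighbour. The gain is that C3 needs no control earlier. The demand is equatorial hydride approach and a cold quench before the acetate can migrate.

28 from 27 and 26: the C2–O bond is cut. The 3-ketone can enolise only toward C2, and conjugate reduction of the enone 26 gives that enolate regiospecifically as 27. The gain is that C2 oxygenation needs no directing group. The demand is 1,4-selective hydride delivery and an oxidant that leaves the two trisubstituted alkenes alone.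

26 from 25, 24 and 23: no skeletal bond is cut. The C3 carbonyl is traced to the C3 silyl ether and the C15 acetate to the C15 silyl ether. Both silyl groups of 23 leave together, and the primary C15 hydroxyl of 24 is then told from the hindered axial C3 hydroxyl by acylation rate. The demand is only that selectivity.

23 from 22: the C7=C8 double bond is cut, which opens ring B. This is the only ring bond whose formation creates no stereocentre and fixes the alkene position by connectivity. The gain is a monocyclic precursor in which C5, C9 and C10 are already set. The demand is site selectivity among four alkenes. The configurations at C3, C5, C9 and C10 of 22 and 23 were checked against 29 and agree.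

22 from 19 and 4: the C11–C12 bond is cut. C12 is allylic, so the chain arrives as the primary allylic bromide 4 with the (E) alkene and C15 oxygen in place, and C11 becomes a primary organometallic. The gain is a five-carbon building block and a ring A fragment whose C9 substituents are short. The demand is substitution at the α-carbon of 4.

19 from 18, 17 and 14: the C9–C10 bond is cut by a [3,3] shift of a C2 ester. This sets the quaternary C10 by suprafacial transfer from the C2 carbinol and sets C9 at once. The two carbon substituents of C9 are assigned so that the enolate carbon carries the isopropenyl unit (C8, C17) and the carboxyl carbon becomes C11. Cyclohexenyl esters prefer a boat-like transition state, in which the enolate substituent cis to the silyloxy group points away from the ring. With this assignment that geometry gives the C9 configuration of 29. The opposite assignment (chain on the enolate carbon, carboxyl turned into the isopropenyl group) would put the chain on the wrong side of C9. The demand is a (Z) ketene acetal and tolerance of the 1,3-interaction with the axial C4 methyl group.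

14 from 12 and 13: the ester C–O bond is cut. The demand is acylation of a hindered allylic alcohol without silyl migration.

12 from 11, 10 and 9: the C2–H and C3–O bonds are cut. The C3 oxygen is placed through the kinetic α′-enolate of 9, and the C2 carbinol is then set cis to it by hydride addition. The gain is that one ring stereocentre (C5) controls both new ones. The demand is attack at C3 anti to the crotyl arm and hydride approach anti to the syn-axial C4 methyl group.

9 from 8, 6 and 5: the C2 oxygen is cut back to C–H, and the crotyl arm to the enone of 5 by reductive alkene transposition. The gain is a commercial starting material that brings ring A, C20 and C5. The demand is that the ring CH2 is oxidised in preference to the crotyl positions.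

4 from 3, 2 and 1: the C–Br bond and the allylic C–O bond are cut back to the (E)-methyl group of protected 1. The demand is (E)-selective allylic oxidation.

## Other disconnections considered

Alternative 1: The cut is through C5–C10 and C8–C9, so that both rings arise at once from the acyclic triene A1. In A1 an (E)-enoate (C9=C10 with the C11 ester) and a 2-silyloxy diene (C5=C6–C7=C8) are tied by the C1–C4 chain carrying the C2/C3 acetonide. The forward key step is a thermal intramolecular Diels–Alder reaction of A1 to the trans-fused bicycle A2.
- In its favour: two rings, two C–C bonds and the C5, C9 and C10 stereocentres form in one concerted step, the cis relation of C11 and C20 follows from the enoate geometry, and the C2/C3 diol is carried from the start. On rings and bonds per step and on the C2/C3 oxygens it is better than the chosen plan, which builds, spends and rebuilds the C2 oxygen.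
- Against it here: a trisubstituted dienophile that must form the quaternary C10 should react sluggishly. The trans ring fusion and the facial sense rest on a four-atom tether and a remote acetonide. A2 carries its alkene at C6=C7 as an enol ether, so C7=C8 must be made afterwards through the C7 ketone by regioselective enolisation toward C8, which reopens the positional ambiguity. C8 is made as a stereocentre and then erased. The C11 ester needs five more carbons.
- Comparison: structurally the cycloaddition is the richer step. Mechanistically the chosen plan fixes the alkene by construction and makes no stereocentre on ring closure. In step count the two should be about equal, since A2 needs about as many steps after the key step as 23.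

Alternative 2: The cut is the C4–C5 bond. Ring A is seen as a ring-expanded cyclopentane, and the substrate is the trans-hydrindane A3 with a C3 tertiary alcohol bearing the isopropenyl group. In the forward step a metal hydride hydrogen-atom transfer (for example Fe(acac)3 with PhSiH3 and an oxidant) gives the C4 tertiary radical. Oxidation to the cation triggers the 1,2-shift of C5 from C3 to C4 and gives the decalin dione A4.
- In its favour: one step delivers ring A, the gem-dimethyl group and the C3 ketone, the oxidation level from which the C2 acetate and axial C3 alcohol are reached. This is better than the chosen plan's detour through a C3 silyl ether. C7=C8 with C17 is already in place. The C5/C10 pair can come from established enantioselective annulation chemistry, equal in reliability to the chiral-pool start.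
- Against it here: C2 and C5 compete as migrating groups, and the enone alkene competes for the hydrogen atom. The C9 ketone of A4 must become a CH bearing the whole C11–C16 chain with the correct configuration. That means addition to a neopentyl carbonyl followed by deoxygenation at an allylic position, where the alkene can shift to C8=C9. The C3 and C9 ketones must be told apart.
- Comparison: structurally the alternative is stronger for ring A and its oxygens. Mechanistically its key step has more branching points (radical, cation, two migrating groups) than a metathesis. The step economy gained in ring A is likely spent again at C9.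

Alternative 3: The cut is the C8–C9 bond. The substrate A5 is a ring A acetonide with an (E)-enoate arm on C10 (C9=C11, C12 ester) and an arm on C5 ending in the (Z)-enol triflate at C8. In the forward step zerovalent palladium formed from Pd(OAc)2 inserts into the C8–O bond, the vinylpalladium adds 6-exo to C9, and HCO2Na reduces the C11 palladium enolate to give A6.
- In its favour: the alkene is fixed at C7=C8 by the position of the triflate, which equals the positional certainty of the metathesis. The C2/C3 diol is in place before ring B closes, which is better than the chosen plan. The start from 5 is shared, which is equal.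
- Against it here: C9 becomes a stereocentre in the ring-closing step and depends on the facial course of the carbopalladation next to the quaternary C10. β-Hydride elimination to a dienoate competes with reduction. The enol triflate must be formed toward C7 and with (Z) geometry from a methyl ketone. The quaternary C10 bearing the enoate arm still has to be built. The C12 ester needs four more carbons.
- Comparison: on alkene placement the two plans are equal, and on the ring A diol the alternative is better. On the security of C9 and the number of selectivity questions in the key step the chosen plan is better. Chain completion costs about the same in both, so total step counts should be close.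

Key step: step 15

## Route

Step 1
Reactants: 1 3-methylbut-2-en-1-ol (prenol)
Product: 2 tert-butyl[(3-methylbut-2-en-1-yl)oxy]diphenylsilane
Conditions: tBuPh2SiCl, imidazole, DMF, 0 °C to rt
Reagents that add atoms: tert-butyl(chloro)diphenylsilane, CC(C)(C)[Si](Cl)(c1ccccc1)c1ccccc1
Why: Imidazole-promoted silylation of a primary alcohol; the silyl ether survives the later oxidation, organometallic coupling and metathesis.

Step 2
Reactants: 2 tert-butyl[(3-methylbut-2-en-1-yl)oxy]diphenylsilane
Product: 3 (E)-4-(tert-butyldiphenylsilyloxy)-2-methylbut-2-en-1-ol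
Conditions: SeO2 (0.5 equiv), tBuOOH, CH2Cl2, 0 °C to rt; NaBH4, MeOH work-up
Reagents that add atoms: selenium dioxide, O=[Se]=O; tert-butyl hydroperoxide, CC(C)(C)OO
Why: Selenium dioxide allylic oxidation (ene reaction, then [2,3]-shift) takes place at the (E)-methyl group of a trisubstituted alkene and should give the (E)-allylic alcohol; the borohydride work-up returns any over-oxidised enal to 3.

Step 3
Reactants: 3 (E)-4-(tert-butyldiphenylsilyloxy)-2-methylbut-2-en-1-ol
Product: 4 (E)-[(4-bromo-3-methylbut-2-en-1-yl)oxy](tert-butyl)diphenylsilane
Conditions: CBr4, PPh3, CH2Cl2, 0 °C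
Reagents that add atoms: carbon tetrabromide, BrC(Br)(Br)Br
Why: Appel bromination of a primary allylic alcohol under neutral conditions; direct displacement at the primary carbon keeps the (E) alkene.

Step 4
Reactants: 5 (R)-α-ionone
Product: 6 (R)-α-ionone p-toluenesulfonylhydrazone
Conditions: TsNHNH2, MeOH, rt
Reagents that add atoms: p-toluenesulfonyl hydrazide, Cc1ccc(cc1)S(=O)(=O)NN
Why: Condensation of the methyl ketone under near-neutral conditions, mild enough to keep the ring alkene out of conjugation and the doubly allylic stereocentre (the future C5) intact.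

Step 5
Reactants: 6 (R)-α-ionone p-toluenesulfonylhydrazone
Product: 8 (R)-6-[(E)-but-2-en-1-yl]-1,5,5-trimethylcyclohex-1-ene, via allylic diazene 7 (not isolated)
Conditions: catecholborane, CHCl3, 0 °C; NaOAc·3H2O, reflux
Reagents that add atoms: none
Why: Kabalka reductive transposition: hydride adds 1,2 to the unsaturated hydrazone, loss of sulfinate gives diazene 7, and its retro-ene loss of N2 delivers hydrogen to the carbon next to the ring and moves the alkene into the (E)-crotyl position; the stereocentre is not touched.

Step 6
Reactants: 8 (R)-6-[(E)-but-2-en-1-yl]-1,5,5-trimethylcyclohex-1-ene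
Product: 9 (R)-4-[(E)-but-2-en-1-yl]-3,5,5-trimethylcyclohex-2-en-1-one
Conditions: Rh2(cap)4 (1 mol %), tBuOOH (70% aq.), K2CO3, CH2Cl2, rt
Reagents that add atoms: tert-butyl hydroperoxide, CC(C)(C)OO
Why: Radical allylic oxidation (hydrogen abstraction by tert-butylperoxyl, mixed peroxide, enone) should prefer the open ring CH2 allylic to the electron-rich trisubstituted alkene over the crotyl CH2, which is screened by the ring and the gem-dimethyl group; the C5 hydrogen is pseudo-equatorial and poorly aligned for abstraction.

Step 7
Reactants: 9 (R)-4-[(E)-but-2-en-1-yl]-3,5,5-trimethylcyclohex-2-en-1-one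
Product: 10 (4S,6R)-4-[(E)-but-2-en-1-yl]-6-hydroxy-3,5,5-trimethylcyclohex-2-en-1-one
Conditions: KN(SiMe3)2, THF, −78 °C; 2-(phenylsulfonyl)-3-phenyloxaziridine, −78 °C; aq. NH4Cl
Reagents that add atoms: 2-(phenylsulfonyl)-3-phenyloxaziridine (Davis oxaziridine), O=S(=O)(c1ccccc1)N1OC1c1ccccc1
Why: Kinetic α′-deprotonation and Davis oxidation of the cross-conjugated dienolate; the oxidant should reach C3 on the face away from the C5 crotyl arm, which is syn-axial to the other face, so the new oxygen ends trans to the arm.

Step 8
Reactants: 10 (4S,6R)-4-[(E)-but-2-en-1-yl]-6-hydroxy-3,5,5-trimethylcyclohex-2-en-1-one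
Product: 11 (4S,6R)-4-[(E)-but-2-en-1-yl]-3,5,5-trimethyl-6-(triethylsilyloxy)cyclohex-2-en-1-one
Conditions: Et3SiCl, imidazole, DMF, 0 °C
Reagents that add atoms: chlorotriethylsilane, CC[Si](Cl)(CC)CC
Why: Silylation of the α-ketol stops ketol isomerisation and keeps the C3 oxygen apart from the C2 oxygen; the triethylsilyl group can later leave with fluoride together with the C15 silyl group.

Step 9
Reactants: 11 (4S,6R)-4-[(E)-but-2-en-1-yl]-3,5,5-trimethyl-6-(triethylsilyloxy)cyclohex-2-en-1-one
Product: 12 (1S,4S,6R)-4-[(E)-but-2-en-1-yl]-3,5,5-trimethyl-6-(triethylsilyloxy)cyclohex-2-en-1-ol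
Conditions: LiBH(sBu)3, THF, −78 °C; AcOH, −78 °C; buffered H2O2 work-up
Reagents that add atoms: none
Why: Bulky-hydride 1,2-reduction (the β-carbon is fully substituted, so conjugate addition is blocked); with the crotyl arm pseudoaxial, the C4 methyl group syn-axial to C2 screens the face that carries the C3 oxygen, hydride enters from the other face, and the carbinol oxygen ends cis to the silyl ether and pseudoaxial; the cold acid quench prevents 1,2-silyl migration.

Step 10
Reactants: 12 (1S,4S,6R)-4-[(E)-but-2-en-1-yl]-3,5,5-trimethyl-6-(triethylsilyloxy)cyclohex-2-en-1-ol; 13 3-methylbut-2-enoic acid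
Product: 14 (1S,4S,6R)-4-[(E)-but-2-en-1-yl]-3,5,5-trimethyl-6-(triethylsilyloxy)cyclohex-2-en-1-yl 3-methylbut-2-enoate
Conditions: DCC, DMAP, CH2Cl2, 0 °C to rt
Reagents that add atoms: none
Why: Steglich esterification; acyl transfer through the acylpyridinium ion copes with the hindered allylic alcohol and keeps the ester conjugated, which matters for the enolate geometry in step 11.

Step 11
Reactants: 14 (1S,4S,6R)-4-[(E)-but-2-en-1-yl]-3,5,5-trimethyl-6-(triethylsilyloxy)cyclohex-2-en-1-yl 3-methylbut-2-enoate
Product: 17 (2R)-2-[(1R,4S,6S)-6-[(E)-but-2-en-1-yl]-1,5,5-trimethyl-4-(triethylsilyloxy)cyclohex-2-en-1-yl]-3-methylbut-3-enoic acid, via silyl ketene acetal 15 (not isolated), via trimethylsilyl ester 16 (not isolated)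
Conditions: LiN(iPr)2, THF, −78 °C; Me3SiCl, Et3N, −78 °C to rt, then 60 °C; aq. citric acid
Reagents that add atoms: none
Why: Ireland–Claisen rearrangement of an ester dienolate: γ-deprotonation of the s-cis enoate gives the (Z) ketene acetal 15 (isopropenyl cis to OSiMe3), and the suprafacial [3,3] shift joins C9 to C10 on the face that the C2 oxygen leaves, trans to the crotyl arm, which sets C10. The boat-like transition state expected for a cyclohexenyl ester (a chair would push the silyloxy carbon onto the ring face that carries the axial C4 methyl group) places the isopropenyl group outward over C20 and H9 toward the ring, which sets C9 as in the target.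

Step 12
Reactants: 17 (2R)-2-[(1R,4S,6S)-6-[(E)-but-2-en-1-yl]-1,5,5-trimethyl-4-(triethylsilyloxy)cyclohex-2-en-1-yl]-3-methylbut-3-enoic acid
Product: 18 (2R)-2-[(1R,4S,6S)-6-[(E)-but-2-en-1-yl]-1,5,5-trimethyl-4-(triethylsilyloxy)cyclohex-2-en-1-yl]-3-methylbut-3-en-1-ol
Conditions: LiAlH4, Et2O, 0 °C to rt
Reagents that add atoms: none
Why: Hydride reduction of the acid through its carboxylate, which cannot enolise, so the allylic C9 centre is not epimerised and the alkene stays out of conjugation.

Step 13
Reactants: 18 (2R)-2-[(1R,4S,6S)-6-[(E)-but-2-en-1-yl]-1,5,5-trimethyl-4-(triethylsilyloxy)cyclohex-2-en-1-yl]-3-methylbut-3-en-1-ol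
Product: 19 (3R)-4-iodo-2-methyl-3-[(1R,4S,6S)-6-[(E)-but-2-en-1-yl]-1,5,5-trimethyl-4-(triethylsilyloxy)cyclohex-2-en-1-yl]but-1-ene
Conditions: I2, PPh3, imidazole, CH2Cl2, 0 °C to rt
Reagents that add atoms: iodine, II
Why: Garegg–Samuelsson iodination of a primary alcohol under buffered conditions that spare the silyl ether and the alkenes.

Step 14
Reactants: 19 (3R)-4-iodo-2-methyl-3-[(1R,4S,6S)-6-[(E)-but-2-en-1-yl]-1,5,5-trimethyl-4-(triethylsilyloxy)cyclohex-2-en-1-yl]but-1-ene; 4 (E)-[(4-bromo-3-methylbut-2-en-1-yl)oxy](tert-butyl)diphenylsilane
Product: 22 tert-butyl{[(2E,6R)-6-[(1S,4S,6S)-6-[(E)-but-2-en-1-yl]-1,5,5-trimethyl-4-(triethylsilyloxy)cyclohex-2-en-1-yl]-3,7-dimethylocta-2,7-dien-1-yl]oxy}diphenylsilane, via alkyllithium 20 (not isolated), via alkylmagnesium bromide 21 (not isolated)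
Conditions: tBuLi (2.1 equiv), Et2O–pentane, −78 °C; MgBr2·OEt2; then 4, Li2CuCl4 (5 mol %), THF, −30 to 0 °C
Reagents that add atoms: none
Why: Iodine–lithium exchange, transmetalation to magnesium and Kochi-type copper-catalysed coupling with a primary allylic bromide, which under these conditions should take place at the α-carbon with retention of the (E) alkene; the C11–C12 bond forms and no stereocentre is involved.

Step 15
Reactants: 22 tert-butyl{[(2E,6R)-6-[(1S,4S,6S)-6-[(E)-but-2-en-1-yl]-1,5,5-trimethyl-4-(triethylsilyloxy)cyclohex-2-en-1-yl]-3,7-dimethylocta-2,7-dien-1-yl]oxy}diphenylsilane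
Product: 23 (3S,5S,9R,10S)-15-(tert-butyldiphenylsilyloxy)-3-(triethylsilyloxy)labda-1,7,13(E)-triene
Conditions: second-generation Grubbs catalyst (H2IMes)(PCy3)Cl2Ru=CHPh (10 mol %), toluene (0.005 M), 80 °C, argon purge
Reagents that add atoms: none
Why: The ruthenium carbene should enter the least hindered alkene, the 1,2-disubstituted crotyl group, to give an alkylidene at C7; [2+2] cycloaddition with the isopropenyl group gives a ruthenacyclobutane whose cycloreversion forms C7=C8 and leaves a ruthenium methylidene, which re-enters the next crotyl group with loss of propene. The closest known reaction type is ring-closing metathesis of a 1,1-disubstituted alkene with a 1,2-disubstituted alkene to a trisubstituted cyclohexene. Ring B closes as a six-membered ring (C5 to C10), the only ring size open to the two arms, and the alkene is held at C7=C8 with C17 on C8 by the connectivity of the isopropenyl carbon. No stereocentre is formed; C5, C9 and C10 were set before and carry no activating group, so they cannot be scrambled, and the trans arms on C5 and C10 can reach each other in a chair-like closure. The step needs site selectivity among four alkenes: the ring A alkene sits in an unstrained ring between the quaternary C10 and the silyloxy-bearing C3, and the side-chain alkene is trisubstituted and could only close an eight-membered ring, so neither should compete. Removal of propene drives the closure and high dilution suppresses cross-metathesis between crotyl arms.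

Step 16
Reactants: 23 (3S,5S,9R,10S)-15-(tert-butyldiphenylsilyloxy)-3-(triethylsilyloxy)labda-1,7,13(E)-triene
Product: 24 (3S,5S,9R,10S)-labda-1,7,13(E)-triene-3,15-diol
Conditions: Bu4NF, THF, rt
Reagents that add atoms: none
Why: Fluoride cleaves both silyl ethers in one operation; nothing base-sensitive is present at this stage.

Step 17
Reactants: 24 (3S,5S,9R,10S)-labda-1,7,13(E)-triene-3,15-diol
Product: 25 (3S,5S,9R,10S)-3-hydroxylabda-1,7,13(E)-trien-15-yl acetate
Conditions: Ac2O (1.1 equiv), pyridine, CH2Cl2, −20 to 0 °C
Reagents that add atoms: acetic anhydride, CC(=O)OC(C)=O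
Why: Acylation should select the primary C15 hydroxyl over the axial C3 hydroxyl, which stands next to the gem-dimethyl carbon.

Step 18
Reactants: 25 (3S,5S,9R,10S)-3-hydroxylabda-1,7,13(E)-trien-15-yl acetate
Product: 26 (5S,9R,10S)-3-oxolabda-1,7,13(E)-trien-15-yl acetate
Conditions: Dess–Martin periodinane, NaHCO3, CH2Cl2, rt
Reagents that add atoms: none
Why: Periodinane oxidation of the hindered axial allylic alcohol to the enone under buffered, neutral conditions that leave the acetate and the alkenes alone.

Step 19
Reactants: 26 (5S,9R,10S)-3-oxolabda-1,7,13(E)-trien-15-yl acetate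
Product: 27 (5S,9R,10S)-3-(trimethylsilyloxy)labda-2,7,13(E)-trien-15-yl acetate
Conditions: LiBH(sBu)3 (1.1 equiv), THF, −78 °C; Me3SiCl, Et3N, −78 to 0 °C; pentane, filtration
Reagents that add atoms: chlorotrimethylsilane, C[Si](C)(C)Cl
Why: Conjugate reduction of a β-unsubstituted cyclohexenone whose carbonyl is screened by the quaternary C4, followed by O-silylation of the enolate, which can only be the C2=C3 isomer; the acetate should survive one equivalent of hydride at −78 °C.

Step 20
Reactants: 27 (5S,9R,10S)-3-(trimethylsilyloxy)labda-2,7,13(E)-trien-15-yl acetate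
Product: 28 (2S,5S,9R,10S)-2-acetoxy-3-oxolabda-7,13(E)-dien-15-yl acetate
Conditions: Pb(OAc)4, CH2Cl2, 0 °C to rt
Reagents that add atoms: lead tetraacetate, CC(=O)O[Pb](OC(C)=O)(OC(C)=O)OC(C)=O
Why: Lead tetraacetate oxidation of a silyl enol ether (Rubottom type): tetravalent lead adds to C2 on the face away from C20 and the axial C4 methyl group and hands an acetate to the same carbon, so the equatorial C2 acetate trans to C20 should result; this is also the thermodynamic epimer, and the trisubstituted alkenes are inert at this temperature.

Step 21
Reactants: 28 (2S,5S,9R,10S)-2-acetoxy-3-oxolabda-7,13(E)-dien-15-yl acetate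
Product: 29 (2S,3R,5S,9R,10S)-2-acetoxy-3-hydroxylabda-7,13(E)-dien-15-yl acetate
Conditions: LiBH(sBu)3 (1.2 equiv), THF, −78 °C; AcOH, −78 °C
Reagents that add atoms: none
Why: Bulky-hydride reduction of a 4,4-dimethyl-3-ketone from the equatorial direction, the axial path being closed to a large reagent by the syn-axial hydrogens at C1 and C5, gives the axial C3 alcohol cis to the C2 acetate; the acid quench at −78 °C protonates the alkoxide before the acetate can migrate.

## Compound list

1 | 3-methylbut-2-en-1-ol (prenol) | CC(C)=CCO | starting material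
2 | tert-butyl[(3-methylbut-2-en-1-yl)oxy]diphenylsilane | CC(C)=CCO[Si](c1ccccc1)(c1ccccc1)C(C)(C)C | intermediate
3 | (E)-4-(tert-butyldiphenylsilyloxy)-2-methylbut-2-en-1-ol | CC(C)(C)[Si](c1ccccc1)(c1ccccc1)OC/C=C(\C)CO | intermediate
4 | (E)-[(4-bromo-3-methylbut-2-en-1-yl)oxy](tert-butyl)diphenylsilane | CC(C)(C)[Si](c1ccccc1)(c1ccccc1)OC/C=C(\C)CBr | intermediate
5 | (R)-α-ionone, (E)-4-[(1R)-2,6,6-trimethylcyclohex-2-en-1-yl]but-3-en-2-one | CC(=O)/C=C/[C@H]1C(C)=CCCC1(C)C | starting material
6 | (R)-α-ionone p-toluenesulfonylhydrazone (C=N geometry not defined) | CC(=NNS(=O)(=O)c1ccc(C)cc1)/C=C/[C@H]1C(C)=CCCC1(C)C | intermediate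
7 | allylic diazene, (E)-3-diazenyl-1-[(1R)-2,6,6-trimethylcyclohex-2-en-1-yl]but-1-ene (both epimers at the nitrogen-bearing carbon) | CC(N=N)/C=C/[C@H]1C(C)=CCCC1(C)C | intermediate (not isolated)
8 | (R)-6-[(E)-but-2-en-1-yl]-1,5,5-trimethylcyclohex-1-ene | C/C=C/C[C@H]1C(C)=CCCC1(C)C | intermediate
9 | (R)-4-[(E)-but-2-en-1-yl]-3,5,5-trimethylcyclohex-2-en-1-one | C/C=C/C[C@H]1C(C)=CC(=O)CC1(C)C | intermediate
10 | (4S,6R)-4-[(E)-but-2-en-1-yl]-6-hydroxy-3,5,5-trimethylcyclohex-2-en-1-one | C/C=C/C[C@@H]1C(C)(C)[C@@H](O)C(=O)C=C1C | intermediate
11 | (4S,6R)-4-[(E)-but-2-en-1-yl]-3,5,5-trimethyl-6-(triethylsilyloxy)cyclohex-2-en-1-one | C/C=C/C[C@@H]1C(C)(C)[C@@H](O[Si](CC)(CC)CC)C(=O)C=C1C | intermediate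
12 | (1S,4S,6R)-4-[(E)-but-2-en-1-yl]-3,5,5-trimethyl-6-(triethylsilyloxy)cyclohex-2-en-1-ol | C/C=C/C[C@@H]1C(C)(C)[C@@H](O[Si](CC)(CC)CC)[C@@H](O)C=C1C | intermediate
13 | 3-methylbut-2-enoic acid | CC(C)=CC(=O)O | starting material
14 | (1S,4S,6R)-4-[(E)-but-2-en-1-yl]-3,5,5-trimethyl-6-(triethylsilyloxy)cyclohex-2-en-1-yl 3-methylbut-2-enoate | C/C=C/C[C@@H]1C(C)(C)[C@@H](O[Si](CC)(CC)CC)[C@@H](OC(=O)C=C(C)C)C=C1C | intermediate
15 | (Z)-trimethylsilyl dienyl ketene acetal of 14 (isopropenyl cis to OSiMe3) | C/C=C/C[C@@H]1C(C)(C)[C@@H](O[Si](CC)(CC)CC)[C@@H](O/C(O[Si](C)(C)C)=C/C(C)=C)C=C1C | intermediate (not isolated)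
16 | trimethylsilyl ester of 17 | C/C=C/C[C@@H]1C(C)(C)[C@@H](O[Si](CC)(CC)CC)C=C[C@@]1(C)[C@H](C(=O)O[Si](C)(C)C)C(C)=C | intermediate (not isolated)
17 | (2R)-2-[(1R,4S,6S)-6-[(E)-but-2-en-1-yl]-1,5,5-trimethyl-4-(triethylsilyloxy)cyclohex-2-en-1-yl]-3-methylbut-3-enoic acid | C/C=C/C[C@@H]1C(C)(C)[C@@H](O[Si](CC)(CC)CC)C=C[C@@]1(C)[C@H](C(=O)O)C(C)=C | intermediate
18 | (2R)-2-[(1R,4S,6S)-6-[(E)-but-2-en-1-yl]-1,5,5-trimethyl-4-(triethylsilyloxy)cyclohex-2-en-1-yl]-3-methylbut-3-en-1-ol | C/C=C/C[C@@H]1C(C)(C)[C@@H](O[Si](CC)(CC)CC)C=C[C@@]1(C)[C@H](CO)C(C)=C | intermediate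
19 | (3R)-4-iodo-2-methyl-3-[(1R,4S,6S)-6-[(E)-but-2-en-1-yl]-1,5,5-trimethyl-4-(triethylsilyloxy)cyclohex-2-en-1-yl]but-1-ene | C/C=C/C[C@@H]1C(C)(C)[C@@H](O[Si](CC)(CC)CC)C=C[C@@]1(C)[C@H](CI)C(C)=C | intermediate
20 | primary alkyllithium from 19 (lithium on C11) | C/C=C/C[C@@H]1C(C)(C)[C@@H](O[Si](CC)(CC)CC)C=C[C@@]1(C)[C@H](C[Li])C(C)=C | intermediate (not isolated)
21 | primary alkylmagnesium bromide from 20 (magnesium on C11) | C/C=C/C[C@@H]1C(C)(C)[C@@H](O[Si](CC)(CC)CC)C=C[C@@]1(C)[C@H](C[Mg]Br)C(C)=C | intermediate (not isolated)
22 | tert-butyl{[(2E,6R)-6-[(1S,4S,6S)-6-[(E)-but-2-en-1-yl]-1,5,5-trimethyl-4-(triethylsilyloxy)cyclohex-2-en-1-yl]-3,7-dimethylocta-2,7-dien-1-yl]oxy}diphenylsilane | C/C=C/C[C@@H]1C(C)(C)[C@@H](O[Si](CC)(CC)CC)C=C[C@@]1(C)[C@H](CC/C(C)=C/CO[Si](c2ccccc2)(c2ccccc2)C(C)(C)C)C(C)=C | intermediate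
23 | (3S,5S,9R,10S)-15-(tert-butyldiphenylsilyloxy)-3-(triethylsilyloxy)labda-1,7,13(E)-triene | CC(C)(C)[Si](c1ccccc1)(c1ccccc1)OC/C=C(\C)CC[C@@H]1C(C)=CC[C@@H]2C(C)(C)[C@@H](O[Si](CC)(CC)CC)C=C[C@@]12C | intermediate
24 | (3S,5S,9R,10S)-labda-1,7,13(E)-triene-3,15-diol | OC/C=C(\C)CC[C@@H]1C(C)=CC[C@@H]2C(C)(C)[C@@H](O)C=C[C@@]12C | intermediate
25 | (3S,5S,9R,10S)-3-hydroxylabda-1,7,13(E)-trien-15-yl acetate | CC(=O)OC/C=C(\C)CC[C@@H]1C(C)=CC[C@@H]2C(C)(C)[C@@H](O)C=C[C@@]12C | intermediate
26 | (5S,9R,10S)-3-oxolabda-1,7,13(E)-trien-15-yl acetate | CC(=O)OC/C=C(\C)CC[C@@H]1C(C)=CC[C@@H]2C(C)(C)C(=O)C=C[C@@]12C | intermediate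
27 | (5S,9R,10S)-3-(trimethylsilyloxy)labda-2,7,13(E)-trien-15-yl acetate | CC(=O)OC/C=C(\C)CC[C@@H]1C(C)=CC[C@@H]2C(C)(C)C(O[Si](C)(C)C)=CC[C@@]12C | intermediate
28 | (2S,5S,9R,10S)-2-acetoxy-3-oxolabda-7,13(E)-dien-15-yl acetate | CC(=O)OC/C=C(\C)CC[C@@H]1C(C)=CC[C@@H]2C(C)(C)C(=O)[C@@H](OC(C)=O)C[C@@]12C | intermediate
29 | (2S,3R,5S,9R,10S)-2-acetoxy-3-hydroxylabda-7,13(E)-dien-15-yl acetate | CC(=O)OC/C=C(\C)CC[C@@H]1C(C)=CC[C@@H]2C(C)(C)[C@@H](O)[C@@H](OC(C)=O)C[C@@]12C | target

## Step count and least certain steps

Total: 21 steps. Longest linear sequence: 18 steps (steps 4 to 21, from 5). The bromide 4 takes 3 steps (steps 1 to 3) and enters at step 14.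

Step 15 (key step). What may go wrong: slow engagement of the 1,1-disubstituted isopropenyl alkene beside the quaternary C10, so that the C7 alkylidene is diverted into intermolecular cross-metathesis of the crotyl arms; alkene migration by ruthenium hydride species formed on catalyst decay is a second risk. Fallback: the ring closure would be moved ahead of the chain attachment. Setting out from 18, the same catalyst would close ring B on a substrate with three alkenes and a small C9 substituent, giving the bicyclic primary alcohol F1. Iodination (I2, PPh3, imidazole) would give the bicyclic iodide F2, and the copper-catalysed coupling of step 14 with 4 would rejoin the route at 23.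

Step 6. What may go wrong: poor site selectivity of hydrogen abstraction (ring CH2 against the crotyl CH2 and methyl group) and over-oxidation. Fallback: the order of oxidation and transposition would be exchanged. Setting out from 5, in which the side-chain alkene is electron-poor and its allylic positions are deactivated, the same allylic oxidation would give (R)-3-oxo-α-ionone F3. Condensation with TsNHNH2 at the less hindered methyl ketone would give the mono-tosylhydrazone F4, and catecholborane followed by NaOAc·3H2O, to which the s-trans ring enone should be inert, would rejoin the route at 9.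

Step 11. What may go wrong: slow rearrangement because the new bond forms syn-axial to the C4 methyl group, and loss of control at C9 if the (E) ketene acetal or a chair-like passage takes part of the flux. Fallback: the roles of the two C9 substituents would be exchanged, so that the same transition-state preference gives the opposite relative configuration at C9. 5-Oxohexanoic acid and triethyl phosphonoacetate (NaH, THF) would give the ester acid F5. iBu2AlH at −78 °C would give the hydroxy acid F6, and tBuPh2SiCl with imidazole followed by mild K2CO3 work-up would give the C8–C15 acid F7. Setting out from 12, esterification with F7 (DCC, DMAP) would give the ester F8. Ireland–Claisen rearrangement would give the acid F9, with the ketene acetal geometry chosen by solvent (THF alone or THF with DMPU) to match the one that proved dominant. MeLi would give the methyl ketone F10, and Cp2Ti(μ-Cl)(μ-CH2)AlMe2 would rejoin the route at 22.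

Step 14. What may go wrong: attack at the γ-carbon of 4 (SN2′) giving a branched 1,1-disubstituted alkene, homocoupling, or protonation of the organometallic before it couples. Fallback: the polarity would be kept but the nucleophile changed to a sulfone-stabilised carbanion, which attacks allylic bromides at the α-carbon. Setting out from 19, PhSO2Na in DMF would give the C11 phenyl sulfone F11. Deprotonation with nBuLi and alkylation with 4 would give the chain-bearing sulfone F12, and reductive desulfonylation (Mg, MeOH) at this non-allylic position would rejoin the route at 22.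

Step 21. What may go wrong: hydride delivery from the axial direction giving the equatorial C3 epimer, or migration of the C2 acetate to the new C3 alkoxide before the quench. Fallback: substrate control would be replaced by catalyst control. Setting out from 28, reduction with catecholborane and (R)-2-methyl-CBS-oxazaborolidine in toluene at −78 °C, with the quaternary C4 as the large group, should deliver hydride to the face that gives the axial alcohol, under non-basic conditions that do not favour acyl migration. It comes back at 29 and no new compound is made on this path (F0).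

## Further compounds

F1 | step 15 | bicyclic primary alcohol, ring-closed 1,7-diene with C3 triethylsilyl ether and C11 hydroxyl (C12 to C16 absent) | OC[C@@H]1C(C)=CC[C@@H]2C(C)(C)[C@@H](O[Si](CC)(CC)CC)C=C[C@@]12C
F2 | step 15 | bicyclic primary iodide corresponding to F1 | IC[C@@H]1C(C)=CC[C@@H]2C(C)(C)[C@@H](O[Si](CC)(CC)CC)C=C[C@@]12C
F3 | step 6 | (R)-3-oxo-α-ionone | CC(=O)/C=C/[C@H]1C(C)=CC(=O)CC1(C)C
F4 | step 6 | side-chain mono-p-toluenesulfonylhydrazone of F3 | CC(=NNS(=O)(=O)c1ccc(C)cc1)/C=C/[C@H]1C(C)=CC(=O)CC1(C)C
F5 | step 11 | (E)-7-ethoxy-5-methyl-7-oxohept-5-enoic acid | CCOC(=O)/C=C(\C)CCCC(=O)O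
F6 | step 11 | (E)-7-hydroxy-5-methylhept-5-enoic acid | OC/C=C(\C)CCCC(=O)O
F7 | step 11 | (E)-7-(tert-butyldiphenylsilyloxy)-5-methylhept-5-enoic acid | CC(C)(C)[Si](c1ccccc1)(c1ccccc1)OC/C=C(\C)CCCC(=O)O
F8 | step 11 | ester of 12 with F7 | C/C=C/C[C@@H]1C(C)(C)[C@@H](O[Si](CC)(CC)CC)[C@@H](OC(=O)CCC/C(C)=C/CO[Si](c2ccccc2)(c2ccccc2)C(C)(C)C)C=C1C
F9 | step 11 | rearranged acid with C8 carboxyl and the full C11–C15 chain on C9 | C/C=C/C[C@@H]1C(C)(C)[C@@H](O[Si](CC)(CC)CC)C=C[C@@]1(C)[C@H](CC/C(C)=C/CO[Si](c2ccccc2)(c2ccccc2)C(C)(C)C)C(=O)O
F10 | step 11 | C8 methyl ketone from F9 | C/C=C/C[C@@H]1C(C)(C)[C@@H](O[Si](CC)(CC)CC)C=C[C@@]1(C)[C@H](CC/C(C)=C/CO[Si](c2ccccc2)(c2ccccc2)C(C)(C)C)C(C)=O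
F11 | step 14 | C11 phenyl sulfone from 19 | C/C=C/C[C@@H]1C(C)(C)[C@@H](O[Si](CC)(CC)CC)C=C[C@@]1(C)[C@H](CS(=O)(=O)c2ccccc2)C(C)=C
F12 | step 14 | C11 phenyl sulfone alkylated with 4 (both epimers at C11) | C/C=C/C[C@@H]1C(C)(C)[C@@H](O[Si](CC)(CC)CC)C=C[C@@]1(C)[C@H](C(C/C(C)=C/CO[Si](c2ccccc2)(c2ccccc2)C(C)(C)C)S(=O)(=O)c2ccccc2)C(C)=C
F0 | step 21 | none | none
A1 | alternative 1 | acyclic triene: (E)-enoate and (5E,7Z)-7-silyloxy diene joined by the C1–C4 chain with C2/C3 acetonide | COC(=O)/C=C(\C)C[C@@H]1OC(C)(C)O[C@@H]1C(C)(C)/C=C/C(O[Si](C)(C)C(C)(C)C)=C/C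
A2 | alternative 1 | trans-fused bicyclic C7 silyl enol ether with C11 methyl ester and C2/C3 acetonide | COC(=O)[C@@H]1[C@H](C)C(O[Si](C)(C)C(C)(C)C)=C[C@@H]2C(C)(C)[C@H]3OC(C)(C)O[C@H]3C[C@@]12C
A3 | alternative 2 | trans-hydrindane 7-en-9-one with C3 tertiary alcohol bearing an isopropenyl group (C3 configuration not decisive) | CC1=CC[C@@H]2C(O)(C(C)=C)CC[C@@]2(C)C1=O
A4 | alternative 2 | trans-decalin 7-ene-3,9-dione with C4 gem-dimethyl | CC1=CC[C@@H]2C(C)(C)C(=O)CC[C@@]2(C)C1=O
A5 | alternative 3 | ring A acetonide with C10 (E)-enoate arm and C5 arm ending in the (Z)-enol triflate at C8 | COC(=O)/C=C/[C@]1(C)C[C@@H]2OC(C)(C)O[C@@H]2C(C)(C)[C@H]1C/C=C(/C)OS(=O)(=O)C(F)(F)F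
A6 | alternative 3 | bicyclic 7-ene with C11–C12 methyl ester and C2/C3 acetonide | COC(=O)C[C@@H]1C(C)=CC[C@@H]2C(C)(C)[C@H]3OC(C)(C)O[C@H]3C[C@@]12C
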